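**Plan**
1. Retrosynthesis (cyclohexenone numbering: C1 ketone, C2 hydroxymethyl, C4 angelate, C5 isopropyl, C6 hydroxytiglate): the two ester C–O bonds and the C2–CH2OH bond are cut first, then the ring bonds C1–C6 and C4–C5 are cut together.
2. Enabling feature: C4(O)–C3=C2–C1(=O) is the C6–C5=C4–C3 diene of a 3-oxy-2-pyrone, and C6(O)–C5(iPr) is the enol double bond of isovaleraldehyde, so one inverse-demand [4+2] addition builds the whole ring.
3. Forward: pyrone ester plus (Z)-silyl enol ether give a 2-oxabicyclo[2.2.2]octenone; LiAlH4 opens the lactone bridge and NaIO4 cuts out its former carbonyl carbon to unveil the C1 ketone; then angelate, hydroxytiglate, hydroxymethyl (Morita–Baylis–Hillman), desilylation.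
4. Stereochemistry: C5/C6 cis from the Z enol ether and endo addition; absolute sense from an (S)-O-methylmandelate on the pyrone oxygen (facial isomers are separable diastereomers); C4 is corrected by oxidation and hydride delivery anti to the C5/C6 groups.

Key step: step 3

Assumption: the phenyl ring of the (S)-O-methylmandelate is taken to shield the pyrone face that does not lead to 7; the two endo diastereomers are separated in any case, and the (R)-acid would be taken if the sense of induction proved opposite.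

Step 1
Reactants: 1 3-methylbutanal (isovaleraldehyde)
Product: 3 tert-butyldimethyl{[(1Z)-3-methylbut-1-en-1-yl]oxy}silane, via potassium (Z)-enolate 2 (not isolated)
Conditions: KH, THF, 0 °C; then TBSCl, 0 °C to rt
Reagents that add atoms: tert-butyldimethylsilyl chloride (TBSCl), CC(C)(C)[Si](C)(C)Cl
Why: KH deprotonates the aldehyde irreversibly to the potassium enolate, expected mainly as the Z isomer, and the silyl chloride traps it on oxygen with retention of geometry (silyl enol ether formation through a metal enolate); the Z geometry later fixes the cis relation of the C5 and C6 substituents.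

Step 2
Reactants: 4 3-hydroxy-2H-pyran-2-one; 5 (2S)-2-methoxy-2-phenylacetic acid
Product: 6 2-oxo-2H-pyran-3-yl (2S)-2-methoxy-2-phenylacetate
Conditions: DCC, DMAP (cat.), CH2Cl2, 0 °C
Reagents that add atoms: none
Why: Steglich esterification of the acidic enolic hydroxyl at low temperature should give the enol ester without racemising the α-methoxy acid and turns the pyrone into an electron-poorer, chiral diene.

Step 3
Reactants: 6 2-oxo-2H-pyran-3-yl (2S)-2-methoxy-2-phenylacetate; 3 tert-butyldimethyl{[(1Z)-3-methylbut-1-en-1-yl]oxy}silane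
Product: 7 (1R,4R,7S,8S)-8-{[tert-butyl(dimethyl)silyl]oxy}-3-oxo-7-(propan-2-yl)-2-oxabicyclo[2.2.2]oct-5-en-4-yl (2S)-2-methoxy-2-phenylacetate (endo adduct: silyloxy and isopropyl groups cis to each other and syn to the C5=C6 bridge)
Conditions: 3 (3 equiv), CH2Cl2, 12 kbar, 25 °C; chromatography
Reagents that add atoms: none
Why: Inverse-electron-demand Diels–Alder reaction in which the HOMO of the silyl enol ether adds across C3 and C6 of the pyrone (LUMO) in an asynchronous concerted process, the nucleophilic isopropyl-bearing carbon bonding to the electrophilic C6 and the oxygen-bearing carbon to C3; the closest known type is the high-pressure cycloaddition of 3-bromo- and 3-sulfonyl-2-pyrones with vinyl and silyl enol ethers. The carbocycle is closed by an intermolecular suprafacial [4+2] addition that leaves the lactone as a two-atom bridge (2-oxabicyclo[2.2.2]octene). C7 and C8 of 7 come out cis because the Z geometry of 3 is retained, and both groups lie syn to the new C5=C6 bond because donor-substituted dienophiles add to 2-pyrones endo; C1 and C4 are fixed by the bicycle. The absolute sense comes from the (S)-O-methylmandelate, whose phenyl ring should shield one diene face as in 1-(O-methylmandeloyloxy)dienes, and the two facial isomers are diastereomers that are separated by chromatography. The step needs regio-, endo- and face selectivity: the first is secured by the polarisation of both partners, the second by the endo preference, the third by the auxiliary, and pressure at room temperature in a neutral medium keeps the enol ether geometry and prevents loss of CO2 from 7.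

Step 4
Reactants: 7 bicyclic lactone
Product: 8 (1S,4R,5S,6S)-6-{[tert-butyl(dimethyl)silyl]oxy}-1-(hydroxymethyl)-5-(propan-2-yl)cyclohex-2-ene-1,4-diol (C4 hydroxyl trans to the isopropyl group)
Conditions: LiAlH4, THF, −20 to 0 °C; Rochelle salt work-up
Reagents that add atoms: none
Why: LiAlH4 reduction opens the strained bridged lactone to the secondary allylic alcohol and a primary alcohol and cleaves the auxiliary ester in the same operation, while the silyl ether and all stereocentres stay untouched (hydride reduction of esters).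

Step 5
Reactants: 8 trans-triol
Product: 9 (4S,5S,6R)-5-{[tert-butyl(dimethyl)silyl]oxy}-4-hydroxy-4-(hydroxymethyl)-6-(propan-2-yl)cyclohex-2-en-1-one
Conditions: MnO2 (activated, excess), CH2Cl2, rt
Reagents that add atoms: none
Why: Activated MnO2 should oxidise only the secondary allylic alcohol (the tertiary allylic and the primary non-allylic hydroxyls do not react), which erases the wrongly configured carbinol centre (allylic oxidation).

Step 6
Reactants: 9 enone diol
Product: 10 (1S,4S,5S,6S)-6-{[tert-butyl(dimethyl)silyl]oxy}-1-(hydroxymethyl)-5-(propan-2-yl)cyclohex-2-ene-1,4-diol (C4 hydroxyl, isopropyl and silyloxy groups all cis)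
Conditions: NaBH4, CeCl3·7H2O, MeOH, −78 °C
Reagents that add atoms: none
Why: Luche 1,2-reduction in which hydride should add from the face opposite to the cis-disposed isopropyl and silyloxy groups on the two neighbouring ring carbons (in either half-chair one of them blocks the other face), setting the new carbinol centre cis to both.

Step 7
Reactants: 10 all-cis triol
Product: 11 (4S,5S,6S)-6-{[tert-butyl(dimethyl)silyl]oxy}-4-hydroxy-5-(propan-2-yl)cyclohex-2-en-1-one
Conditions: NaIO4, THF/pH 7 buffer, 0 °C
Reagents that add atoms: none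
Why: Periodate (Malaprade) cleavage of the only free 1,2-diol removes the former lactone carbon and unveils the C1 ketone in conjugation with the ring double bond, the silyl ether keeping the neighbouring C6–O out of the cleavage.

Step 8
Reactants: 11 hydroxy enone; 12 (2Z)-2-methylbut-2-enoic acid (angelic acid); 13 2,4,6-trichlorobenzoyl chloride
Product: 15 (1S,5S,6S)-5-{[tert-butyl(dimethyl)silyl]oxy}-4-oxo-6-(propan-2-yl)cyclohex-2-en-1-yl (2Z)-2-methylbut-2-enoate, via mixed anhydride 14 (not isolated)
Conditions: 12, 13, Et3N, toluene, rt; then 11, 80 °C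
Reagents that add atoms: none
Why: Yamaguchi esterification in which the mixed anhydride, formed without DMAP, should acylate the hindered alcohol on heating with retention at carbon and without Z to E isomerisation of the acyl group, as known for angelates of hindered secondary alcohols.

Step 9
Reactants: 15 silyl ether angelate
Product: 16 (1S,5S,6R)-5-hydroxy-4-oxo-6-(propan-2-yl)cyclohex-2-en-1-yl (2Z)-2-methylbut-2-enoate
Conditions: HF·pyridine, pyridine, THF, 0 °C to rt
Reagents that add atoms: none
Why: Fluoride desilylation under buffered, mildly acidic conditions should free the secondary hydroxyl without acyl migration or enolisation of the resulting α-hydroxy ketone.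

Step 10
Reactants: 17 {[tert-butyl(dimethyl)silyl]oxy}acetaldehyde; 18 ethyl 2-(triphenyl-λ5-phosphanylidene)propanoate
Product: 19 ethyl (2E)-4-{[tert-butyl(dimethyl)silyl]oxy}-2-methylbut-2-enoate
Conditions: CH2Cl2, rt
Reagents that add atoms: none
Why: Wittig olefination with the stabilised, α-methyl-substituted ylide should give the E trisubstituted enoate.

Step 11
Reactants: 19 ethyl ester
Product: 20 (2E)-4-{[tert-butyl(dimethyl)silyl]oxy}-2-methylbut-2-enoic acid
Conditions: LiOH, THF/MeOH/H2O, rt; then dilute HCl to pH 4, 0 °C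
Reagents that add atoms: lithium hydroxide (its oxygen ends in the carboxyl group), [Li+].[OH-]
Why: Saponification of the ethyl ester followed by careful acidification should leave the primary silyl ether and the E double bond intact.

Step 12
Reactants: 16 α-hydroxy ketone; 20 silyl-protected hydroxytiglic acid
Product: 21 (1S,5S,6S)-5-{[(2E)-4-{[tert-butyl(dimethyl)silyl]oxy}-2-methylbut-2-enoyl]oxy}-4-oxo-6-(propan-2-yl)cyclohex-2-en-1-yl (2Z)-2-methylbut-2-enoate
Conditions: DCC, DMAP (cat.), CH2Cl2, 0 °C
Reagents that add atoms: none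
Why: Steglich esterification of the α-hydroxy ketone at low temperature should acylate the hydroxyl with retention, and the E acid is configurationally stable under these conditions.

Step 13
Reactants: 21 diester enone
Product: 22 (1S,5S,6S)-5-{[(2E)-4-{[tert-butyl(dimethyl)silyl]oxy}-2-methylbut-2-enoyl]oxy}-3-(hydroxymethyl)-4-oxo-6-(propan-2-yl)cyclohex-2-en-1-yl (2Z)-2-methylbut-2-enoate
Conditions: 37% aq. CH2O, DMAP (cat.), THF/H2O, rt
Reagents that add atoms: formaldehyde, C=O
Why: Morita–Baylis–Hillman reaction in which DMAP adds to the enone β-carbon and the resulting enolate is hydroxymethylated at the α-carbon before the catalyst is expelled, the two β-substituted enoate esters being unreactive towards the amine.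

Step 14
Reactants: 22 silyl ether
Product: 23 (1S,5S,6S)-5-{[(2E)-4-hydroxy-2-methylbut-2-enoyl]oxy}-3-(hydroxymethyl)-4-oxo-6-(propan-2-yl)cyclohex-2-en-1-yl (2Z)-2-methylbut-2-enoate (CNP0281432.2)
Conditions: HF·pyridine, pyridine, THF, 0 °C
Reagents that add atoms: none
Why: Fluoride cleavage of the primary allylic silyl ether under buffered conditions should leave both esters, the enone and the epimerisable α-acyloxy ketone centre untouched.

**Compound list**
1 | 3-methylbutanal | CC(C)CC=O | starting material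
2 | potassium (1Z)-3-methylbut-1-en-1-olate | CC(C)/C=C\[O-].[K+] | intermediate
3 | tert-butyldimethyl{[(1Z)-3-methylbut-1-en-1-yl]oxy}silane | CC(C)/C=C\O[Si](C)(C)C(C)(C)C | intermediate
4 | 3-hydroxy-2H-pyran-2-one | OC1=CC=COC1=O | starting material
5 | (2S)-2-methoxy-2-phenylacetic acid | CO[C@H](C(=O)O)c1ccccc1 | starting material
6 | 2-oxo-2H-pyran-3-yl (2S)-2-methoxy-2-phenylacetate | CO[C@H](C(=O)OC1=CC=COC1=O)c1ccccc1 | intermediate
7 | (1R,4R,7S,8S)-8-{[tert-butyl(dimethyl)silyl]oxy}-3-oxo-7-(propan-2-yl)-2-oxabicyclo[2.2.2]oct-5-en-4-yl (2S)-2-methoxy-2-phenylacetate | O=C1O[C@@H]2C=C[C@@]1(OC(=O)[C@@H](OC)c3ccccc3)[C@@H](O[Si](C)(C)C(C)(C)C)[C@H]2C(C)C | intermediate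
8 | (1S,4R,5S,6S)-6-{[tert-butyl(dimethyl)silyl]oxy}-1-(hydroxymethyl)-5-(propan-2-yl)cyclohex-2-ene-1,4-diol | O[C@@H]1C=C[C@](O)(CO)[C@@H](O[Si](C)(C)C(C)(C)C)[C@H]1C(C)C | intermediate
9 | (4S,5S,6R)-5-{[tert-butyl(dimethyl)silyl]oxy}-4-hydroxy-4-(hydroxymethyl)-6-(propan-2-yl)cyclohex-2-en-1-one | O=C1C=C[C@](O)(CO)[C@@H](O[Si](C)(C)C(C)(C)C)[C@H]1C(C)C | intermediate
10 | (1S,4S,5S,6S)-6-{[tert-butyl(dimethyl)silyl]oxy}-1-(hydroxymethyl)-5-(propan-2-yl)cyclohex-2-ene-1,4-diol | O[C@H]1C=C[C@](O)(CO)[C@@H](O[Si](C)(C)C(C)(C)C)[C@H]1C(C)C | intermediate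
11 | (4S,5S,6S)-6-{[tert-butyl(dimethyl)silyl]oxy}-4-hydroxy-5-(propan-2-yl)cyclohex-2-en-1-one | O[C@H]1C=CC(=O)[C@@H](O[Si](C)(C)C(C)(C)C)[C@H]1C(C)C | intermediate
12 | (2Z)-2-methylbut-2-enoic acid (angelic acid) | C/C=C(/C)C(=O)O | starting material
13 | 2,4,6-trichlorobenzoyl chloride | O=C(Cl)c1c(Cl)cc(Cl)cc1Cl | starting material
14 | (2Z)-2-methylbut-2-enoic 2,4,6-trichlorobenzoic anhydride | C/C=C(/C)C(=O)OC(=O)c1c(Cl)cc(Cl)cc1Cl | intermediate
15 | (1S,5S,6S)-5-{[tert-butyl(dimethyl)silyl]oxy}-4-oxo-6-(propan-2-yl)cyclohex-2-en-1-yl (2Z)-2-methylbut-2-enoate | C/C=C(/C)C(=O)O[C@H]1C=CC(=O)[C@@H](O[Si](C)(C)C(C)(C)C)[C@H]1C(C)C | intermediate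
16 | (1S,5S,6R)-5-hydroxy-4-oxo-6-(propan-2-yl)cyclohex-2-en-1-yl (2Z)-2-methylbut-2-enoate | C/C=C(/C)C(=O)O[C@H]1C=CC(=O)[C@@H](O)[C@H]1C(C)C | intermediate
17 | {[tert-butyl(dimethyl)silyl]oxy}acetaldehyde | O=CCO[Si](C)(C)C(C)(C)C | starting material
18 | ethyl 2-(triphenyl-λ5-phosphanylidene)propanoate | CCOC(=O)C(C)=P(c1ccccc1)(c1ccccc1)c1ccccc1 | starting material
19 | ethyl (2E)-4-{[tert-butyl(dimethyl)silyl]oxy}-2-methylbut-2-enoate | CCOC(=O)/C(C)=C/CO[Si](C)(C)C(C)(C)C | intermediate
20 | (2E)-4-{[tert-butyl(dimethyl)silyl]oxy}-2-methylbut-2-enoic acid | OC(=O)/C(C)=C/CO[Si](C)(C)C(C)(C)C | intermediate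
21 | (1S,5S,6S)-5-{[(2E)-4-{[tert-butyl(dimethyl)silyl]oxy}-2-methylbut-2-enoyl]oxy}-4-oxo-6-(propan-2-yl)cyclohex-2-en-1-yl (2Z)-2-methylbut-2-enoate | C/C=C(/C)C(=O)O[C@H]1C=CC(=O)[C@@H](OC(=O)/C(C)=C/CO[Si](C)(C)C(C)(C)C)[C@H]1C(C)C | intermediate
22 | (1S,5S,6S)-5-{[(2E)-4-{[tert-butyl(dimethyl)silyl]oxy}-2-methylbut-2-enoyl]oxy}-3-(hydroxymethyl)-4-oxo-6-(propan-2-yl)cyclohex-2-en-1-yl (2Z)-2-methylbut-2-enoate | C/C=C(/C)C(=O)O[C@H]1C=C(CO)C(=O)[C@@H](OC(=O)/C(C)=C/CO[Si](C)(C)C(C)(C)C)[C@H]1C(C)C | intermediate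
23 | (1S,5S,6S)-5-{[(2E)-4-hydroxy-2-methylbut-2-enoyl]oxy}-3-(hydroxymethyl)-4-oxo-6-(propan-2-yl)cyclohex-2-en-1-yl (2Z)-2-methylbut-2-enoate | C/C=C(/C)C(=O)O[C@H]1C=C(CO)C(=O)[C@@H](OC(=O)/C(C)=C/CO)[C@H]1C(C)C | target

**Step count**
Total: 14 steps. Longest linear sequence: 11 steps (steps 1, 3, 4, 5, 6, 7, 8, 9, 12, 13, 14).

**Steps most likely to fail**

Step 3. The distant ester may discriminate the two pyrone faces poorly and the two endo adducts may not separate. The fallback replaces auxiliary control by an enzymatic kinetic resolution and sets out from 4. Acylation with pivaloyl chloride and pyridine gives 2-oxo-2H-pyran-3-yl pivalate F1. Cycloaddition with 3 under the conditions of step 3 gives the racemic endo pivalate adduct F2. Steps 4 to 7 are run unchanged on the racemate, so that 8, 9, 10 and 11 each arise with their mirror image: the ent-trans-triol F3, the ent-enone diol F4, the ent-all-cis triol F5 and the ent-hydroxy enone F6. Immobilised Candida antarctica lipase B with vinyl acetate in tert-butyl methyl ether at 30 °C should, by the empirical size rule for lipases, acetylate the (4R)-alcohol to the acetate of the ent-hydroxy enone F7 and leave 11. After chromatography the fallback comes back to the route at 11.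

Step 8. Acyl transfer to the hindered hydroxyl may not take place, or the activated acid may isomerise from Z to E. The fallback uses substitution at carbon instead of acyl transfer and sets out from 8. NaIO4 under the conditions of step 7 gives the C4-epimeric trans-hydroxy enone F8. Mitsunobu reaction of F8 with 12 (PPh3, DIAD, toluene, 0 °C) should give the angelate with inversion; the acid is never activated and cannot isomerise. The fallback comes back to the route at 15 and makes steps 5 to 7 unnecessary.

Step 13. The amine may epimerise the α-acyloxy ketone centre or trigger elimination, and conjugate addition to the hindered β-carbon may be slow. The fallback uses cross-coupling instead of amine catalysis and sets out from 21. Iodine and pyridine in CH2Cl2 give the 2-iodo enone F9. Stille coupling of F9 with (tributylstannyl)methanol, Pd(PPh3)4 (zerovalent palladium), dioxane, 80 °C, should give the hydroxymethyl enone. The fallback comes back to the route at 22.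

**Further compounds**
F1 | step 3 | 2-oxo-2H-pyran-3-yl 2,2-dimethylpropanoate | CC(C)(C)C(=O)OC1=CC=COC1=O
F2 | step 3 | rac-(1R,4R,7S,8S)-8-{[tert-butyl(dimethyl)silyl]oxy}-3-oxo-7-(propan-2-yl)-2-oxabicyclo[2.2.2]oct-5-en-4-yl 2,2-dimethylpropanoate (racemate; one enantiomer drawn) | O=C1O[C@@H]2C=C[C@@]1(OC(=O)C(C)(C)C)[C@@H](O[Si](C)(C)C(C)(C)C)[C@H]2C(C)C
F3 | step 3 | (1R,4S,5R,6R)-6-{[tert-butyl(dimethyl)silyl]oxy}-1-(hydroxymethyl)-5-(propan-2-yl)cyclohex-2-ene-1,4-diol (mirror image of 8) | O[C@H]1C=C[C@@](O)(CO)[C@H](O[Si](C)(C)C(C)(C)C)[C@@H]1C(C)C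
F4 | step 3 | (4R,5R,6S)-5-{[tert-butyl(dimethyl)silyl]oxy}-4-hydroxy-4-(hydroxymethyl)-6-(propan-2-yl)cyclohex-2-en-1-one (mirror image of 9) | O=C1C=C[C@@](O)(CO)[C@H](O[Si](C)(C)C(C)(C)C)[C@@H]1C(C)C
F5 | step 3 | (1R,4R,5R,6R)-6-{[tert-butyl(dimethyl)silyl]oxy}-1-(hydroxymethyl)-5-(propan-2-yl)cyclohex-2-ene-1,4-diol (mirror image of 10) | O[C@@H]1C=C[C@@](O)(CO)[C@H](O[Si](C)(C)C(C)(C)C)[C@@H]1C(C)C
F6 | step 3 | (4R,5R,6R)-6-{[tert-butyl(dimethyl)silyl]oxy}-4-hydroxy-5-(propan-2-yl)cyclohex-2-en-1-one (mirror image of 11) | O[C@@H]1C=CC(=O)[C@H](O[Si](C)(C)C(C)(C)C)[C@@H]1C(C)C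
F7 | step 3 | (1R,5R,6R)-5-{[tert-butyl(dimethyl)silyl]oxy}-4-oxo-6-(propan-2-yl)cyclohex-2-en-1-yl acetate | CC(=O)O[C@@H]1C=CC(=O)[C@H](O[Si](C)(C)C(C)(C)C)[C@@H]1C(C)C
F8 | step 8 | (4R,5S,6S)-6-{[tert-butyl(dimethyl)silyl]oxy}-4-hydroxy-5-(propan-2-yl)cyclohex-2-en-1-one | O[C@@H]1C=CC(=O)[C@@H](O[Si](C)(C)C(C)(C)C)[C@H]1C(C)C
F9 | step 13 | (1R,5S,6S)-5-{[(2E)-4-{[tert-butyl(dimethyl)silyl]oxy}-2-methylbut-2-enoyl]oxy}-3-iodo-4-oxo-6-(propan-2-yl)cyclohex-2-en-1-yl (2Z)-2-methylbut-2-enoate | C/C=C(/C)C(=O)O[C@H]1C=C(I)C(=O)[C@@H](OC(=O)/C(C)=C/CO[Si](C)(C)C(C)(C)C)[C@H]1C(C)C
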